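**Retrosynthetic overview**

1. The strategy rests on ring A (C1–C5, C10): four contiguous stereocentres C3(OH)–C4(C18 methyl, C19 acid)–C5–C10(C20 methyl), two of them quaternary, with the C3 oxygen next to the C4 carboxyl. This is the pattern left by a 1-siloxydiene adding to a 2-methyl-2-enoate.
2. Target 40 ⇐ cycloadduct 35 (C1=C2 hydrogenation, oxidation at C7 and C16, C16 methylenation, deprotection) ⇐ triene 34 by one intramolecular Diels–Alder reaction that forms C5–C10 and C3–C4 and closes rings A and B.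
3. 34 ⇐ a bicyclo[3.2.1]octane (rings C and D) carrying a Z-enoate arm on C6 (Still–Gennari) and an E,E-siloxydiene on C9 (silylation of an enal). C9 and C11 are set cis on the α face by Ireland–Claisen transfer from O12 to C9 and iodolactonisation onto C11.
4. Bicycle ⇐ 4,4-disubstituted cyclohexenone by intramolecular aldol (C13–C16). C8 and C6 ⇐ Ireland–Claisen transfer from the oxygen of an (R)-cyclohexenol made by CBS reduction.
5. Ring order: C (present from the start), D (step 6), then A and B together (step 22).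

Key step: step 22

Convention: gibberellane numbering is used throughout (ring B = C5, C6, C8, C9, C10; ring C = C8, C9, C11–C14; ring D = C8, C14, C13, C16, C15). β is the face of H5, H9 and the C15–C16 bridge.

Remark: C7 is carried as CH2OBn and C16 as CH–OBn through the cycloaddition. A C7 ester would make C6–H a vinylogous malonate proton and the C5 aldehyde an enolised formyl ester, and a free C16 ketone would be silylated in step 21. Both carbons are oxidised in step 24.

Assumption: the C16 carbinol formed in step 6 (drawn as the exo epimer, oxygen anti to the C9–C12 bridge) and C10 in compounds 21–33 (left undefined) may be epimer mixtures. This is of no consequence, since both carbons become sp2 later (steps 24 and 21).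

**Route**

Step 1
Reactants: 1 3-ethoxycyclohex-2-en-1-one; 2 (1,3-dioxolan-2-ylmethyl)magnesium bromide
Product: 4 3-(1,3-dioxolan-2-ylmethyl)cyclohex-2-en-1-one, via carbinol adduct 3 (not isolated)
Conditions: THF, −20 → 0 °C; then 1 M HCl, 0 °C, 15 min
Reagents that add atoms: water, O
Why: Stork–Danheiser sequence: 1,2-addition to the vinylogous ester, then acid-induced loss of the tertiary hydroxyl and hydrolysis of the enol ether transpose the carbonyl and give the 3-substituted enone, the brief cold acid leaving the dioxolane in place.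

Step 2
Reactants: 4 3-(1,3-dioxolan-2-ylmethyl)cyclohex-2-en-1-one
Product: 5 (R)-3-(1,3-dioxolan-2-ylmethyl)cyclohex-2-en-1-ol
Conditions: (S)-2-methyl-CBS-oxazaborolidine (10 mol%), catecholborane, toluene, −78 °C
Reagents that add atoms: none
Why: Corey–Bakshi–Shibata reduction: the alkenyl side of the enone acts as the large group, so the (S)-catalyst should deliver hydride to give the (R)-carbinol (C11), and catecholborane avoids hydroboration of the alkene.

Step 3
Reactants: 5 (R)-3-(1,3-dioxolan-2-ylmethyl)cyclohex-2-en-1-ol; 6 3-(benzyloxy)propanoic acid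
Product: 7 (R)-3-(1,3-dioxolan-2-ylmethyl)cyclohex-2-en-1-yl 3-(benzyloxy)propanoate
Conditions: DCC, DMAP (cat.), CH2Cl2, 0 °C → rt
Reagents that add atoms: none
Why: Steglich esterification under neutral conditions acylates the allylic alcohol without ionising it, so C11 keeps its configuration.

Step 4
Reactants: 7 (R)-3-(1,3-dioxolan-2-ylmethyl)cyclohex-2-en-1-yl 3-(benzyloxy)propanoate
Product: 11 methyl 3-(benzyloxy)-2-[1-(1,3-dioxolan-2-ylmethyl)cyclohex-2-en-1-yl]propanoate (quaternary C8 and tertiary C6 configured as in the SMILES), via silyl ketene acetal 8 (not isolated), via trimethylsilyl ester 9 (not isolated), via carboxylic acid 10 (not isolated)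
Conditions: LiN(i-Pr)2, THF–DMPU, −78 °C; Me3SiCl; → 60 °C; aqueous work-up; Me3SiCHN2, MeOH–toluene, 0 °C
Reagents that add atoms: trimethylsilyldiazomethane, C[Si](C)(C)C=[N+]=[N-]
Why: Ireland–Claisen rearrangement: the suprafacial [3,3] shift delivers C6 to C8 on the face of the departing C11–O bond (chirality transfer sets the quaternary C8), and the (Z)-silyl ketene acetal (CH2OBn cis to OSiMe3), reacting through the boat-like transition state usual for cyclohex-2-enyl esters, sets C6; the crude acid is esterified.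

Step 5
Reactants: 11 methyl 3-(benzyloxy)-2-[1-(1,3-dioxolan-2-ylmethyl)cyclohex-2-en-1-yl]propanoate
Product: 12 methyl 3-(benzyloxy)-2-[1-(1,3-dioxolan-2-ylmethyl)-4-oxocyclohex-2-en-1-yl]propanoate (C12 ketone)
Conditions: Rh2(C6H10NO)4 (dirhodium tetrakis(caprolactamate), 1 mol%), t-BuOOH (70% aq.), K2CO3, CH2Cl2, rt
Reagents that add atoms: tert-butyl hydroperoxide, CC(C)(C)OO
Why: Catalytic allylic C–H oxidation with tert-butyl hydroperoxide: C12 is the only allylic C–H position because C8 is quaternary, and the peroxy radical should be trapped at this unhindered end of the allyl radical, giving the 4,4-disubstituted cyclohexenone.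

Step 6
Reactants: 12 methyl 3-(benzyloxy)-2-[1-(1,3-dioxolan-2-ylmethyl)-4-oxocyclohex-2-en-1-yl]propanoate
Product: 14 methyl 3-(benzyloxy)-2-(6-hydroxy-4-oxobicyclo[3.2.1]oct-2-en-1-yl)propanoate (C16 carbinol; C12 ketone; C9=C11), via keto aldehyde 13 (not isolated)
Conditions: 2 M HCl, THF, 40 °C
Reagents that add atoms: water, O
Why: Acetal hydrolysis followed by intramolecular aldol addition (5-(enolexo)-exo-trig): the enone can enolise only towards C13 because C8 is quaternary, and bridging to the C15–C16 arm fixes C13 by ring constraint and closes ring D, while either C16 epimer serves.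

Step 7
Reactants: 14 methyl 3-(benzyloxy)-2-(6-hydroxy-4-oxobicyclo[3.2.1]oct-2-en-1-yl)propanoate
Product: 15 methyl 3-(benzyloxy)-2-[6-(benzyloxy)-4-oxobicyclo[3.2.1]oct-2-en-1-yl]propanoate
Conditions: benzyl 2,2,2-trichloroacetimidate, TfOH (cat.), CH2Cl2–cyclohexane, 0 °C
Reagents that add atoms: benzyl 2,2,2-trichloroacetimidate, N=C(OCc1ccccc1)C(Cl)(Cl)Cl
Why: Acid-catalysed O-benzylation with the trichloroacetimidate protects the β-hydroxy ketone without base, so retro-aldol opening is avoided.

Step 8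
Reactants: 15 methyl 3-(benzyloxy)-2-[6-(benzyloxy)-4-oxobicyclo[3.2.1]oct-2-en-1-yl]propanoate
Product: 16 3-(benzyloxy)-2-[6-(benzyloxy)-4-hydroxybicyclo[3.2.1]oct-2-en-1-yl]propan-1-ol (12β-OH syn to the C15–C16 bridge; C5 primary alcohol)
Conditions: i-Bu2AlH (5 equiv), CH2Cl2, −78 → 0 °C
Reagents that add atoms: none
Why: Hydride reduction reduces the ester to the C5 primary alcohol and the enone in 1,2-fashion, hydride adding to C12 axially from the α face (anti to the C15–C16 bridge, which shields the β face) to give the pseudo-equatorial 12β-alcohol.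

Step 9
Reactants: 16 the diol of step 8
Product: 17 primary mono-propanoate: 3-(benzyloxy)-2-[6-(benzyloxy)-4-hydroxybicyclo[3.2.1]oct-2-en-1-yl]propyl propanoate (12β-OH free)
Conditions: EtCOCl (1.05 equiv), 2,4,6-collidine, CH2Cl2, −78 °C
Reagents that add atoms: propanoyl chloride, CCC(=O)Cl
Why: Chemoselective acylation: with the hindered, weakly nucleophilic base at low temperature the acyl chloride should esterify the primary C5 hydroxyl much faster than the secondary allylic C12 hydroxyl next to the C13 bridgehead, so the two alcohols are told apart and no stereocentre is touched.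

Step 10
Reactants: 17 the mono-propanoate of step 9; 18 propanoic acid
Product: 19 bis-propanoate: 3-(benzyloxy)-2-[6-(benzyloxy)-4-(propanoyloxy)bicyclo[3.2.1]oct-2-en-1-yl]propyl propanoate (12α-ester anti to the C15–C16 bridge)
Conditions: PPh3, DIAD, THF, 0 °C → rt
Reagents that add atoms: none
Why: Mitsunobu esterification displaces the activated allylic C12 oxygen by SN2 with inversion, giving the pseudo-axial 12α-propanoate (C9 is neopentyl, so SN2' attack is not expected), and the primary ester is inert under these neutral conditions.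

Step 11
Reactants: 19 the bis-propanoate of step 10
Product: 22 C9α-(1-carboxyethyl) Δ11 alkene in which the primary propanoate is retained, via bis ketene acetal 20 (not isolated), via silyl ester 21 (not isolated)
Conditions: LiN(i-Pr)2 (2.6 equiv), Me3SiCl–Et3N, THF, −78 → 65 °C; then 1 M HCl
Reagents that add atoms: none
Why: Ireland–Claisen rearrangement: the suprafacial [3,3] shift moves the C10 carbon from the 12α oxygen to the α face of C9 (sets C9 with H9 β) and shifts the alkene to C11=C12, while the primary silyl ketene acetal has no allyl partner and reverts to the propanoate on work-up, and the configuration at C10 does not matter.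

Step 12
Reactants: 22 the acid of step 11
Product: 23 iodolactone (cis-fused γ-lactone O11–C1(=O)–C10–C9; 12β-iodide)
Conditions: I2, NaHCO3, MeCN, 0 °C, dark
Reagents that add atoms: iodine, II
Why: Iodolactonisation (5-exo): the carboxylate on the α-face arm at C9 can reach only the α face of C11, so the C11–O bond is set α and cis to C10, with iodine anti on C12.

Step 13
Reactants: 23 the iodolactone of step 12
Product: 24 lactone (C12 methylene)
Conditions: Bu3SnH, AIBN (cat.), toluene, 80 °C
Reagents that add atoms: none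
Why: Radical-chain dehalogenation replaces the secondary iodide by hydrogen without touching a stereocentre.

Step 14
Reactants: 24 the lactone of step 13
Product: 25 diol Weinreb amide (C11 α-OH; C5 primary OH; C1 N-methoxy-N-methylamide)
Conditions: MeNH(OMe)·HCl, AlMe3 (excess), CH2Cl2, 0 → 40 °C
Reagents that add atoms: N,O-dimethylhydroxylamine hydrochloride, CNOC.Cl
Why: Weinreb aminolysis with MeAl(Cl)N(OMe)Me, formed from AlMe3 and the amine hydrochloride, opens the γ-lactone to the hydroxy amide and at the same time cleaves the primary propanoate, with no stereocentre involved.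

Step 15
Reactants: 25 the diol Weinreb amide of step 14
Product: 26 bis-TBS ether
Conditions: TBSOTf, 2,6-lutidine, CH2Cl2, −78 → 0 °C
Reagents that add atoms: tert-butyldimethylsilyl trifluoromethanesulfonate, CC(C)(C)[Si](C)(C)OS(=O)(=O)C(F)(F)F
Why: Silylation with the silyl triflate protects both hydroxyls at once and stops the γ-hydroxy amide from closing back to the lactone.

Step 16
Reactants: 26 the bis-TBS ether of step 15
Product: 27 C5 primary alcohol (C11 OTBS kept)
Conditions: HF·pyridine, pyridine, THF, 0 °C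
Reagents that add atoms: none
Why: Selective desilylation: buffered fluoride cleaves the primary silyl ether much faster than the hindered secondary one at C11.

Step 17
Reactants: 27 the primary alcohol of step 16
Product: 28 C5 aldehyde
Conditions: Dess–Martin periodinane, NaHCO3, CH2Cl2, 0 °C → rt
Reagents that add atoms: none
Why: Dess–Martin oxidation under buffered conditions gives the α-branched β-benzyloxy aldehyde without epimerising C6 or eliminating benzyl alcohol.

Step 18
Reactants: 28 the aldehyde of step 17; 29 methyl 2-[bis(2,2,2-trifluoroethoxy)phosphoryl]propanoate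
Product: 30 Z-enoate (C5=C4; ester C19 cis to C6; C18 methyl trans)
Conditions: KN(SiMe3)2, 18-crown-6, THF, −78 °C
Reagents that add atoms: none
Why: Still–Gennari olefination: the trifluoroethyl phosphonate with a dissociated potassium counter-ion eliminates under kinetic control to the Z-trisubstituted enoate, and the weakly basic anion leaves C6 and the Weinreb amide untouched.

Step 19
Reactants: 30 the Z-enoate of step 18
Product: 31 C1 aldehyde
Conditions: Cp2Zr(H)Cl, THF, rt
Reagents that add atoms: none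
Why: Reduction with Cp2Zr(H)Cl (Schwartz reduction) converts the tertiary amide to the aldehyde chemoselectively in the presence of the methyl ester.

Step 20
Reactants: 31 the aldehyde of step 19; 32 (triphenylphosphoranylidene)acetaldehyde
Product: 33 (E)-enal (C1=C2; C3 aldehyde; C10–H γ to the carbonyl)
Conditions: toluene, 80 °C
Reagents that add atoms: none
Why: Wittig reaction with the stabilised formyl ylide gives the E-enal by two-carbon homologation and does not react with the ester.

Step 21
Reactants: 33 the enal of step 20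
Product: 34 triene: (1E,3E)-1-siloxy-4-methyldiene on C9 and Z-enoate on C6
Conditions: TBSOTf, Et3N, CH2Cl2, −78 → −20 °C
Reagents that add atoms: tert-butyldimethylsilyl trifluoromethanesulfonate, CC(C)(C)[Si](C)(C)OS(=O)(=O)C(F)(F)F
Why: Silyl dienol ether formation by O-silylation and γ-deprotonation at C10: the s-trans oxocarbenium ion gives the E C2=C3 bond, and allylic strain should place the bulky C9 trans to C2 and the C20 methyl cis on the new C10=C1 bond, which also removes the C10 stereocentre.

Step 22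
Reactants: 34 the triene of step 21
Product: 35 cycloadduct (rings A–D; C1=C2; 3β-OTBS; 11α-OTBS; C19 methyl ester α; C18 β; C20 α; C7 and C16 benzyl ethers)
Conditions: toluene (0.005 M), BHT, 160 °C, sealed base-washed tube
Reagents that add atoms: none
Why: Thermal intramolecular Diels–Alder reaction, a concerted asynchronous suprafacial [4+2] cycloaddition in which the siloxy-activated diene terminus C10 bonds to the enoate β-carbon C5 and C3 bonds to C4, the electronically matched orientation that the C9–C8–C6 tether also enforces; the closest known reaction type is the thermal cyclisation of ester-activated 1,3,8-nonatrienes to trans-hydrindenes. Ring A closes as the new cyclohexene through both new bonds, and ring B closes as the five-membered ring C5–C6–C8–C9–C10 spanned by the three-atom tether. C3 and C10 follow from the E,E-diene (OTBS and C9 both outside and hence cis, C20 inside), and C4 and C5 from the Z-enoate (C19 cis to C6). The dienophile face is chosen by C6: allylic 1,3-strain with the cis ester holds H6 in the alkene plane, so C8 and the diene lie on one face and the C7 arm ends trans to C4 on ring B. The step needs the ester-exo, trans-fused mode (C6 exo, C11 and C20 syn on ring B), which is supported by the exo-ester preference of 2-methylacrylate-type dienophiles and by the anti arrangement of the tether. High dilution, a radical inhibitor and base-washed glass protect the silyl dienol ether at the temperature needed to form two quaternary carbons.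

Step 23
Reactants: 35 the cycloadduct of step 22
Product: 36 saturated diol (C7 primary OH; C16 secondary OH)
Conditions: H2 (1 atm), Pd/C, EtOAc, rt
Reagents that add atoms: none
Why: Heterogeneous hydrogenation saturates the cis-disubstituted C1=C2 bond and removes both benzyl ethers by hydrogenolysis, while the silyl ethers and the ester stay.

Step 24
Reactants: 36 the diol of step 23
Product: 37 16-keto 7-acid
Conditions: (n-Pr4N)RuO4 (10 mol%), N-methylmorpholine N-oxide monohydrate, MeCN, rt
Reagents that add atoms: water, O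
Why: Ley–Griffith oxidation in the presence of water takes the primary alcohol through the aldehyde hydrate to the C7 acid and the secondary alcohol to the C16 ketone in one operation.

Step 25
Reactants: 37 the keto acid of step 24
Product: 38 16-methylene 7-acid
Conditions: Ph3PCH3Br, KOt-Bu, THF, 0 → 50 °C (excess ylide)
Reagents that add atoms: methyltriphenylphosphonium bromide, C[P+](c1ccccc1)(c1ccccc1)c1ccccc1.[Br-]
Why: Wittig methylenation of the C16 ketone with excess ylide, the C7 acid being carried as its carboxylate, which also protects C6 from epimerisation.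

Step 26
Reactants: 38 the methylene acid of step 25
Product: 39 7,19-diacid bis-TBS ether
Conditions: NaSEt, DMF, 80 °C; then dilute HCl
Reagents that add atoms: none
Why: SN2 demethylation by thiolate at the methyl carbon frees the axial, doubly neopentyl C19 acid that resists saponification, and the C3 silyl ether is kept so that no β-alkoxide can start a retro-aldol at C3–C4.

Step 27
Reactants: 39 the diacid bis-silyl ether of step 26
Product: 40 target, CNP0232910.1
Conditions: HF (48% aq.), MeCN, rt
Reagents that add atoms: none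
Why: Fluoride-mediated desilylation under mildly acidic conditions frees the C3 and C11 hydroxyls without isomerising the exocyclic alkene and without a base that could epimerise C3.

**Compound list**

1 | 3-ethoxycyclohex-2-en-1-one | CCOC1=CC(=O)CCC1 | starting material
2 | (1,3-dioxolan-2-ylmethyl)magnesium bromide | Br[Mg]CC1OCCO1 | starting material
3 | 1-(1,3-dioxolan-2-ylmethyl)-3-ethoxycyclohex-2-en-1-ol (bromomagnesium alkoxide in the flask) | CCOC1=CC(O)(CC2OCCO2)CCC1 | intermediate (not isolated)
4 | 3-(1,3-dioxolan-2-ylmethyl)cyclohex-2-en-1-one | O=C1C=C(CC2OCCO2)CCC1 | intermediate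
5 | (R)-3-(1,3-dioxolan-2-ylmethyl)cyclohex-2-en-1-ol | O[C@H]1C=C(CC2OCCO2)CCC1 | intermediate
6 | 3-(benzyloxy)propanoic acid | OC(=O)CCOCc1ccccc1 | starting material
7 | (R)-3-(1,3-dioxolan-2-ylmethyl)cyclohex-2-en-1-yl 3-(benzyloxy)propanoate | O=C(CCOCc1ccccc1)O[C@H]1C=C(CC2OCCO2)CCC1 | intermediate
8 | (Z)-O-trimethylsilyl ketene acetal of 7 (CH2OBn cis to OSiMe3) | C[Si](C)(C)O/C(=C\COCc1ccccc1)O[C@H]1C=C(CC2OCCO2)CCC1 | intermediate (not isolated)
9 | trimethylsilyl ester of acid 10 | C[Si](C)(C)OC(=O)[C@H](COCc1ccccc1)[C@]1(CC2OCCO2)C=CCCC1 | intermediate (not isolated)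
10 | 3-(benzyloxy)-2-[1-(1,3-dioxolan-2-ylmethyl)cyclohex-2-en-1-yl]propanoic acid | OC(=O)[C@H](COCc1ccccc1)[C@]1(CC2OCCO2)C=CCCC1 | intermediate (not isolated)
11 | methyl ester of 10 | COC(=O)[C@H](COCc1ccccc1)[C@]1(CC2OCCO2)C=CCCC1 | intermediate
12 | methyl 3-(benzyloxy)-2-[1-(1,3-dioxolan-2-ylmethyl)-4-oxocyclohex-2-en-1-yl]propanoate | COC(=O)[C@H](COCc1ccccc1)[C@]1(CC2OCCO2)C=CC(=O)CC1 | intermediate
13 | methyl 3-(benzyloxy)-2-[4-oxo-1-(2-oxoethyl)cyclohex-2-en-1-yl]propanoate | COC(=O)[C@H](COCc1ccccc1)[C@]1(CC=O)C=CC(=O)CC1 | intermediate (not isolated)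
14 | methyl 3-(benzyloxy)-2-(6-hydroxy-4-oxobicyclo[3.2.1]oct-2-en-1-yl)propanoate (16-exo-OH) | O[C@@H]1C[C@]2([C@@H](COCc3ccccc3)C(=O)OC)C[C@H]1C(=O)C=C2 | intermediate
15 | methyl 3-(benzyloxy)-2-[6-(benzyloxy)-4-oxobicyclo[3.2.1]oct-2-en-1-yl]propanoate | c1ccccc1CO[C@@H]2C[C@]3([C@@H](COCc4ccccc4)C(=O)OC)C[C@H]2C(=O)C=C3 | intermediate
16 | 3-(benzyloxy)-2-[6-(benzyloxy)-4-hydroxybicyclo[3.2.1]oct-2-en-1-yl]propan-1-ol (12β-OH) | c1ccccc1CO[C@@H]2C[C@]3([C@@H](COCc4ccccc4)CO)C[C@H]2[C@H](O)C=C3 | intermediate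
17 | primary mono-propanoate of 16 (12β-OH free) | c1ccccc1CO[C@@H]2C[C@]3([C@@H](COCc4ccccc4)COC(=O)CC)C[C@H]2[C@H](O)C=C3 | intermediate
18 | propanoic acid | CCC(=O)O | starting material
19 | bis-propanoate with inverted C12 (12α-ester) | c1ccccc1CO[C@@H]2C[C@]3([C@@H](COCc4ccccc4)COC(=O)CC)C[C@H]2[C@@H](OC(=O)CC)C=C3 | intermediate
20 | bis(O-trimethylsilyl ketene acetal) of 19 | c1ccccc1CO[C@@H]2C[C@]3([C@@H](COCc4ccccc4)COC(=CC)O[Si](C)(C)C)C[C@H]2[C@@H](OC(=CC)O[Si](C)(C)C)C=C3 | intermediate (not isolated)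
21 | trimethylsilyl ester of 22, primary ester still as silyl ketene acetal | c1ccccc1CO[C@@H]2C[C@]3([C@@H](COCc4ccccc4)COC(=CC)O[Si](C)(C)C)C[C@H]2C=C[C@H]3C(C)C(=O)O[Si](C)(C)C | intermediate (not isolated)
22 | C9α-(1-carboxyethyl) Δ11-alkene, primary propanoate | c1ccccc1CO[C@@H]2C[C@]3([C@@H](COCc4ccccc4)COC(=O)CC)C[C@H]2C=C[C@H]3C(C)C(=O)O | intermediate
23 | 12β-iodo 1,11α-lactone | c1ccccc1CO[C@@H]2C[C@]3([C@@H](COCc5ccccc5)COC(=O)CC)C[C@H]2[C@H](I)[C@@H]4[C@H]3C(C)C(=O)O4 | intermediate
24 | 1,11α-lactone | c1ccccc1CO[C@@H]2C[C@]3([C@@H](COCc5ccccc5)COC(=O)CC)C[C@H]2C[C@@H]4[C@H]3C(C)C(=O)O4 | intermediate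
25 | diol Weinreb amide (11α-OH, C5 OH) | c1ccccc1CO[C@@H]2C[C@]3([C@@H](COCc4ccccc4)CO)C[C@H]2C[C@@H](O)[C@H]3C(C)C(=O)N(C)OC | intermediate
26 | bis-TBS ether of 25 | c1ccccc1CO[C@@H]2C[C@]3([C@@H](COCc4ccccc4)CO[Si](C)(C)C(C)(C)C)C[C@H]2C[C@@H](O[Si](C)(C)C(C)(C)C)[C@H]3C(C)C(=O)N(C)OC | intermediate
27 | C5 primary alcohol, 11α-OTBS | c1ccccc1CO[C@@H]2C[C@]3([C@@H](COCc4ccccc4)CO)C[C@H]2C[C@@H](O[Si](C)(C)C(C)(C)C)[C@H]3C(C)C(=O)N(C)OC | intermediate
28 | C5 aldehyde | c1ccccc1CO[C@@H]2C[C@]3([C@@H](COCc4ccccc4)C=O)C[C@H]2C[C@@H](O[Si](C)(C)C(C)(C)C)[C@H]3C(C)C(=O)N(C)OC | intermediate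
29 | methyl 2-[bis(2,2,2-trifluoroethoxy)phosphoryl]propanoate | COC(=O)C(C)P(=O)(OCC(F)(F)F)OCC(F)(F)F | starting material
30 | Z-enoate Weinreb amide | c1ccccc1CO[C@@H]2C[C@]3([C@@H](COCc4ccccc4)/C=C(/C)C(=O)OC)C[C@H]2C[C@@H](O[Si](C)(C)C(C)(C)C)[C@H]3C(C)C(=O)N(C)OC | intermediate
31 | Z-enoate C1 aldehyde | c1ccccc1CO[C@@H]2C[C@]3([C@@H](COCc4ccccc4)/C=C(/C)C(=O)OC)C[C@H]2C[C@@H](O[Si](C)(C)C(C)(C)C)[C@H]3C(C)C=O | intermediate
32 | (triphenylphosphoranylidene)acetaldehyde | O=CC=P(c1ccccc1)(c1ccccc1)c1ccccc1 | starting material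
33 | Z-enoate (E)-enal | c1ccccc1CO[C@@H]2C[C@]3([C@@H](COCc4ccccc4)/C=C(/C)C(=O)OC)C[C@H]2C[C@@H](O[Si](C)(C)C(C)(C)C)[C@H]3C(C)/C=C/C=O | intermediate
34 | cycloaddition precursor: E,E-siloxydiene on C9, Z-enoate on C6 | c1ccccc1CO[C@@H]2C[C@]3([C@@H](COCc4ccccc4)/C=C(/C)C(=O)OC)C[C@H]2C[C@@H](O[Si](C)(C)C(C)(C)C)[C@H]3/C(C)=C/C=C/O[Si](C)(C)C(C)(C)C | intermediate
35 | cycloadduct: 1,2-dehydro, 3β,11α-bis-OTBS, 19-methyl ester, 7-O-benzyl, 16-O-benzyl | c1ccccc1CO[C@@H]2C[C@]34C[C@H]2C[C@@H](O[Si](C)(C)C(C)(C)C)[C@H]3[C@]5(C)C=C[C@H](O[Si](C)(C)C(C)(C)C)[C@@](C)(C(=O)OC)[C@H]5[C@@H]4COCc6ccccc6 | intermediate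
36 | saturated 7,16-diol | O[C@@H]1C[C@]23C[C@H]1C[C@@H](O[Si](C)(C)C(C)(C)C)[C@H]2[C@]1(C)CC[C@H](O[Si](C)(C)C(C)(C)C)[C@@](C)(C(=O)OC)[C@H]1[C@@H]3CO | intermediate
37 | 16-keto 7-acid 19-methyl ester | O=C1C[C@]23C[C@H]1C[C@@H](O[Si](C)(C)C(C)(C)C)[C@H]2[C@]1(C)CC[C@H](O[Si](C)(C)C(C)(C)C)[C@@](C)(C(=O)OC)[C@H]1[C@@H]3C(=O)O | intermediate
38 | 16-methylene 7-acid 19-methyl ester | C=C1C[C@]23C[C@H]1C[C@@H](O[Si](C)(C)C(C)(C)C)[C@H]2[C@]1(C)CC[C@H](O[Si](C)(C)C(C)(C)C)[C@@](C)(C(=O)OC)[C@H]1[C@@H]3C(=O)O | intermediate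
39 | 16-methylene 7,19-diacid bis-TBS ether | C=C1C[C@]23C[C@H]1C[C@@H](O[Si](C)(C)C(C)(C)C)[C@H]2[C@]1(C)CC[C@H](O[Si](C)(C)C(C)(C)C)[C@@](C)(C(=O)O)[C@H]1[C@@H]3C(=O)O | intermediate
40 | CNP0232910.1 (3β,11α-dihydroxy-gibberell-16-ene-7,19-dioic acid skeleton) | C=C1C[C@]23C[C@H]1C[C@@H](O)[C@H]2[C@]1(C)CC[C@H](O)[C@@](C)(C(=O)O)[C@H]1[C@@H]3C(=O)O | target

**Step count and risks**

Total step count: 27. Longest linear sequence: 27 steps (from 1).

Steps most likely to fail:

1. Step 22 (cycloaddition). The ester-endo, cis-fused transition state may compete, because the required ester-exo mode places C11 next to the inside C20 methyl on the diene, and the two modes are not far apart for Z-enoates. The fallback exchanges the roles of the two C4 substituents so that the wanted trans-fused mode becomes the ester-endo mode. It sets out from aldehyde 28 and returns at 39. Aldehyde 28 is condensed (Wittig, toluene, 90 °C) with methyl 3-(benzyloxy)-2-(triphenylphosphoranylidene)propanoate F1 (from methyl (triphenylphosphoranylidene)acetate and benzyl chloromethyl ether, then base) to give the E-enoate F2, with the ester trans and CH2OBn cis to C6. The operations of steps 19–21 then give aldehyde F3, enal F4 and triene F5. Heating F5 gives adduct F6 with the ester β (future C18) and CH2OBn α (future C19). i-Bu2AlH reduces the ester to alcohol F7, and I2/PPh3/imidazole gives iodide F8. H2 with Pd/C and Et3N removes iodine and the three benzyl groups and saturates C1=C2 to give triol F9. (n-Pr4N)RuO4 with N-methylmorpholine N-oxide monohydrate gives the keto diacid F10, and Ph3P=CH2 then gives 39.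

2. Step 12 (iodolactonisation). The iodonium ion has to form on the β face of C11=C12, under the C15–C16 bridge, and this may be too slow, so the alkene could be left unchanged or trapped by an external nucleophile. The fallback is a Brønsted-acid hydrolactonisation: acid 22 with TfOH (cat.) in CH2Cl2 at 0 °C is protonated at C12, and the α-disposed carboxyl captures C11. This gives lactone 24 directly and makes step 13 unnecessary; no new compound arises.

3. Step 4 (first Ireland–Claisen). Competition of the chair-like transition state, or β-elimination of benzyl alkoxide from the ester enolate, could erode the C6 configuration or the yield. The fallback separates the two tasks; it sets out from 5 and comes back at acid 10, which is esterified to 11 as in step 4. Johnson–Claisen rearrangement of 5 with triethyl orthoacetate (EtCO2H cat., 140 °C) sets C8 alone and gives ethyl ester F11. LiOH gives acid F12. The mixed pivalic anhydride and the lithium salt of (R)-4-benzyl-1,3-oxazolidin-2-one give imide F13. Alkylation of its sodium enolate (NaN(SiMe3)2, THF, −78 °C) with benzyl chloromethyl ether sets C6 under auxiliary control and gives the benzyloxymethylated imide F14; the base-only conditions spare the dioxolane. LiOH–H2O2 (THF–H2O, 0 °C) then removes the auxiliary to give acid 10.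

Further compounds
F1 | step 22 | methyl 3-(benzyloxy)-2-(triphenylphosphoranylidene)propanoate | COC(=O)C(COCc1ccccc1)=P(c1ccccc1)(c1ccccc1)c1ccccc1
F2 | step 22 | E-enoate Weinreb amide (ester trans to C6, CH2OBn cis) | c1ccccc1CO[C@@H]2C[C@]3([C@@H](COCc4ccccc4)/C=C(\COCc5ccccc5)C(=O)OC)C[C@H]2C[C@@H](O[Si](C)(C)C(C)(C)C)[C@H]3C(C)C(=O)N(C)OC
F3 | step 22 | E-enoate C1 aldehyde | c1ccccc1CO[C@@H]2C[C@]3([C@@H](COCc4ccccc4)/C=C(\COCc5ccccc5)C(=O)OC)C[C@H]2C[C@@H](O[Si](C)(C)C(C)(C)C)[C@H]3C(C)C=O
F4 | step 22 | E-enoate (E)-enal | c1ccccc1CO[C@@H]2C[C@]3([C@@H](COCc4ccccc4)/C=C(\COCc5ccccc5)C(=O)OC)C[C@H]2C[C@@H](O[Si](C)(C)C(C)(C)C)[C@H]3C(C)/C=C/C=O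
F5 | step 22 | triene with E-enoate and E,E-siloxydiene | c1ccccc1CO[C@@H]2C[C@]3([C@@H](COCc4ccccc4)/C=C(\COCc5ccccc5)C(=O)OC)C[C@H]2C[C@@H](O[Si](C)(C)C(C)(C)C)[C@H]3/C(C)=C/C=C/O[Si](C)(C)C(C)(C)C
F6 | step 22 | cycloadduct with 4β-CO2Me and 4α-CH2OBn | c1ccccc1CO[C@@H]2C[C@]34C[C@H]2C[C@@H](O[Si](C)(C)C(C)(C)C)[C@H]3[C@]5(C)C=C[C@H](O[Si](C)(C)C(C)(C)C)[C@@](C(=O)OC)(COCc7ccccc7)[C@H]5[C@@H]4COCc6ccccc6
F7 | step 22 | 18-alcohol | c1ccccc1CO[C@@H]2C[C@]34C[C@H]2C[C@@H](O[Si](C)(C)C(C)(C)C)[C@H]3[C@]5(C)C=C[C@H](O[Si](C)(C)C(C)(C)C)[C@@](CO)(COCc7ccccc7)[C@H]5[C@@H]4COCc6ccccc6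
F8 | step 22 | 18-iodide | c1ccccc1CO[C@@H]2C[C@]34C[C@H]2C[C@@H](O[Si](C)(C)C(C)(C)C)[C@H]3[C@]5(C)C=C[C@H](O[Si](C)(C)C(C)(C)C)[C@@](CI)(COCc7ccccc7)[C@H]5[C@@H]4COCc6ccccc6
F9 | step 22 | saturated 7,16,19-triol | O[C@@H]1C[C@]23C[C@H]1C[C@@H](O[Si](C)(C)C(C)(C)C)[C@H]2[C@]1(C)CC[C@H](O[Si](C)(C)C(C)(C)C)[C@@](C)(CO)[C@H]1[C@@H]3CO
F10 | step 22 | 16-keto 7,19-diacid bis-TBS ether | O=C1C[C@]23C[C@H]1C[C@@H](O[Si](C)(C)C(C)(C)C)[C@H]2[C@]1(C)CC[C@H](O[Si](C)(C)C(C)(C)C)[C@@](C)(C(=O)O)[C@H]1[C@@H]3C(=O)O
F0 | step 12 | none | none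
F11 | step 4 | ethyl 2-[1-(1,3-dioxolan-2-ylmethyl)cyclohex-2-en-1-yl]acetate | CCOC(=O)C[C@]1(CC2OCCO2)C=CCCC1
F12 | step 4 | 2-[1-(1,3-dioxolan-2-ylmethyl)cyclohex-2-en-1-yl]acetic acid | OC(=O)C[C@]1(CC2OCCO2)C=CCCC1
F13 | step 4 | N-acyl (R)-4-benzyl-1,3-oxazolidin-2-one of F12 | O=C(C[C@]1(CC2OCCO2)C=CCCC1)N3[C@H](Cc4ccccc4)COC3=O
F14 | step 4 | benzyloxymethylated imide | O=C([C@H](COCc5ccccc5)[C@]1(CC2OCCO2)C=CCCC1)N3[C@H](Cc4ccccc4)COC3=O
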